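**Retrosynthetic overview**
- The free 5-OH is unmasked last, by chelation-controlled cleavage of the peri (5-O) methyl ether of the fully methylated flavone.
- Ring C (the pyranone) is disconnected at O1–C8a. It is closed by a new dehydrogenative enol O–H / aryl C–H coupling of an open-chain 1,3-diaryl-1,3-diketone that has no ortho-phenol, so a cheap 2,4,5-trimethoxyphenyl unit maps onto the 5,7,8-trioxygenated ring A.
- The diketone is disconnected at C2–C3 by a crossed Claisen condensation of 2,4,5-trimethoxyacetophenone (ring A, C4, C3) with methyl 2,5-dimethoxybenzoate (ring B, C2).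
- Rings A and B are bought with all five oxygens in place; only ring C is built. Order: C2–C3 bond, ring C, then 5-OH.

Assumption: the target SMILES has no stereocentre or other stereogenic element, so the "single enantiomer" is the achiral compound itself and no step needs stereocontrol.
Assumption: salts and chelates that persist in the flask until work-up are numbered as intermediates; short-lived radical ions are described in words only.

**Step 1**
Reactants: 1 methyl ketone 2,4,5-trimethoxyacetophenone; 2 methyl 2,5-dimethoxybenzoate
Product: 4 diketone 1-(2,5-dimethoxyphenyl)-3-(2,4,5-trimethoxyphenyl)propane-1,3-dione, via sodium enolate 3 (not isolated)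
Conditions: NaH (2.5 equiv), 2 (1.2 equiv), THF, reflux, 6 h; then aq. HCl (1 mol/L), 0 °C
Reagents that add atoms: sodium hydride, [Na+].[H-] (its sodium is found in intermediate 3 only)
Why: Crossed Claisen condensation: the sodium enolate of methyl ketone 1 acylates the non-enolisable ester 2, and irreversible deprotonation of the acidic 1,3-diketone to chelated enolate 3 drives the equilibrium; the methyl ethers are inert and no stereocentre is formed.

**Step 2**
Reactants: 4 diketone 1-(2,5-dimethoxyphenyl)-3-(2,4,5-trimethoxyphenyl)propane-1,3-dione
Product: 5 pentamethoxyflavone 2-(2,5-dimethoxyphenyl)-5,7,8-trimethoxy-4H-chromen-4-one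
Conditions: 9-mesityl-3,6-di-tert-butyl-10-phenylacridinium tetrafluoroborate (5 mol%), Co(dmgH)2(py)Cl (5 mol%; dmgH = dimethylglyoximato, py = pyridine), degassed MeCN/HFIP 4:1 (0.05 mol/L), 450 nm LEDs, Ar, 25 °C, 24 h
Reagents that add atoms: none
Why: Proposed new method: an acceptorless dehydrogenative enol O–H/aryl C–H coupling (radical-cation oxa-cyclisation) in which the excited 9-mesityl-3,6-di-tert-butyl-10-phenylacridinium ion (about +2.0 volts vs SCE) oxidises the more electron-rich 2,4,5-trimethoxyphenyl ring of 4 (estimated +1.4 volts, against about +1.65 volts for the dimethoxyphenyl ring) to its radical cation; HFIP opens the hydrogen-bonded enol chelate so that the enol oxygen on the carbon bearing ring B can add to C6 of ring A (the only position the tether allows, giving a six-membered ring; ortho to a methoxy donor); the resulting cyclohexadienyl radical, stabilised by the adjacent OMe and the acyl group, gives up a proton and an electron to Co(dmgH)2(py)Cl, which releases H2 and returns the acridinium ion; the closest known reaction type is the photoredox/Co(dmgH)2(py)Cl or anodic dehydrogenative C–H/O–H lactonisation of biaryl-2-carboxylic acids to benzocoumarins and arene radical-cation C–H amination, with the diketone enol acting here as a vinylogous carboxylic acid; no stereocentre is formed.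

**Step 3**
Reactants: 5 pentamethoxyflavone 2-(2,5-dimethoxyphenyl)-5,7,8-trimethoxy-4H-chromen-4-one
Product: 7 target 5-hydroxy-7,8,2',5'-tetramethoxyflavone, via dichloroboron chelate 6 (not isolated)
Conditions: BCl3 (1.0 mol/L in CH2Cl2, 2.0 equiv), CH2Cl2, −78 to 0 °C, 1 h; then H2O, rt
Reagents that add atoms: boron trichloride, ClB(Cl)Cl (boron and chlorine are found in intermediate 6 only)
Why: Chelation-controlled Lewis-acid ether cleavage (selective peri O-demethylation): BCl3 bridges the C4 carbonyl and the 5-OMe oxygen in a six-membered chelate, chloride removes only that methyl group to give 6, and water frees the hydrogen-bonded 5-OH; the 7-, 8-, 2'- and 5'-methoxy groups cannot chelate the carbonyl and survive at or below 0 °C.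

**Compound list**
1 | 2,4,5-trimethoxyacetophenone (1-(2,4,5-trimethoxyphenyl)ethan-1-one) | CC(=O)c1cc(OC)c(OC)cc1OC | starting material
2 | methyl 2,5-dimethoxybenzoate | COC(=O)c1cc(OC)ccc1OC | starting material
3 | sodium (Z)-1-(2,5-dimethoxyphenyl)-3-oxo-3-(2,4,5-trimethoxyphenyl)prop-1-en-1-olate (chelated enolate of 4) | [Na+].[O-]/C(=C\C(=O)c1cc(OC)c(OC)cc1OC)c1cc(OC)ccc1OC | intermediate
4 | 1-(2,5-dimethoxyphenyl)-3-(2,4,5-trimethoxyphenyl)propane-1,3-dione (present mainly as its chelated enol) | COc1ccc(OC)c(C(=O)CC(=O)c2cc(OC)c(OC)cc2OC)c1 | intermediate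
5 | 2-(2,5-dimethoxyphenyl)-5,7,8-trimethoxy-4H-chromen-4-one (5,7,8,2',5'-pentamethoxyflavone) | COc1ccc(OC)c(-c2cc(=O)c3c(OC)cc(OC)c(OC)c3o2)c1 | intermediate
6 | 5-O-dichloroboryl chelate of 7,8,2',5'-tetramethoxyflavone (boron on the 5-oxygen, coordinated by the C4 carbonyl) | COc1ccc(OC)c(-c2cc(=O)c3c(OB(Cl)Cl)cc(OC)c(OC)c3o2)c1 | intermediate
7 | 5-hydroxy-7,8,2',5'-tetramethoxyflavone (2-(2,5-dimethoxyphenyl)-5-hydroxy-7,8-dimethoxy-4H-chromen-4-one), achiral | COc1ccc(OC)c(-c2cc(=O)c3c(O)cc(OC)c(OC)c3o2)c1 | target

**Totals**
Total step count: 3. Longest linear sequence: 3 steps (both partners of step 1 are commercial).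

**Steps most likely to fail**

Step 2 (the proposed new ring closure) is the most likely to fail. The hole may sit on ring B and close there to an isomeric chromone. The enol oxygen may add reversibly without rearomatisation. A para-dimethoxy pair may be oxidatively demethylated to a quinone if water is present, or the diketone may be oxidised at its central carbon. The fallback is known chemistry; it sets out from ester 2 and comes back at 5. Ester 2 is condensed with the catalogue compound 2-hydroxy-3,4,6-trimethoxyacetophenone F3 through its phenoxide–enolate dianion (LiN(SiMe3)2, 3.2 equiv, THF, −78 °C to rt). This C-acylation gives the ortho-hydroxy diketone 1-(2,5-dimethoxyphenyl)-3-(2-hydroxy-3,4,6-trimethoxyphenyl)propane-1,3-dione F4. Classical acid-catalysed cyclodehydration (catalytic H2SO4, AcOH, 100 °C) then closes ring C through the single phenol oxygen and returns to the route at pentamethoxyflavone 5. The only free OH is flanked by the 3-OMe group, so the 5,7,8-pattern is fixed.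

Step 3 is second. The cleavage may not stop at the 5-OMe (the vicinal 7,8-dimethoxy pair can also bind boron), or the boron chelate may resist hydrolysis. The fallback sets out from 5 and comes back at 7. It swaps selective cleavage for selective alkylation: excess BBr3 (8 equiv, CH2Cl2, −78 °C to rt) removes all five methyl groups to give 5,7,8,2',5'-pentahydroxyflavone F5, handled under argon. Me2SO4 (4.1 equiv) with K2CO3 in refluxing acetone then methylates the four ordinary phenols; the 5-OH, hydrogen-bonded to the C4 carbonyl, is the least nucleophilic and stays free. This returns directly to target 7.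

Step 1 is third. Ester 2 is electron-rich and ortho-substituted, so it is a sluggish acyl acceptor, and ketone 1 can self-condense. The fallback sets out from ester 2 and comes back at 4. It makes the C2–C3 bond by aldol addition and adjusts the oxidation level afterwards. i-Bu2AlH (1.05 equiv, CH2Cl2, −78 °C) reduces 2 to 2,5-dimethoxybenzaldehyde F1. The lithium enolate of ketone 1 (LiN(i-Pr)2, THF, −78 °C) adds to it to give racemic 3-(2,5-dimethoxyphenyl)-3-hydroxy-1-(2,4,5-trimethoxyphenyl)propan-1-one F2, whose single stereocentre is erased in the next operation. Oxidation of this β-hydroxy ketone with 2-iodoxybenzoic acid (EtOAc, 75 °C) returns to the route at diketone 4.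

**Further compounds**
F1 | step 1 | 2,5-dimethoxybenzaldehyde | COc1ccc(OC)c(C=O)c1
F2 | step 1 | racemic 3-(2,5-dimethoxyphenyl)-3-hydroxy-1-(2,4,5-trimethoxyphenyl)propan-1-one | COc1ccc(OC)c(C(O)CC(=O)c2cc(OC)c(OC)cc2OC)c1
F3 | step 2 | 2-hydroxy-3,4,6-trimethoxyacetophenone | CC(=O)c1c(O)c(OC)c(OC)cc1OC
F4 | step 2 | 1-(2,5-dimethoxyphenyl)-3-(2-hydroxy-3,4,6-trimethoxyphenyl)propane-1,3-dione | COc1ccc(OC)c(C(=O)CC(=O)c2c(O)c(OC)c(OC)cc2OC)c1
F5 | step 3 | 5,7,8,2',5'-pentahydroxyflavone | Oc1ccc(O)c(-c2cc(=O)c3c(O)cc(O)c(O)c3o2)c1
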